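The runs stem from a simulated flask on assumed constants; scatter was added.

**North-east first.** The north-east run was one of two earlier runs, and from them I had to reckon ring in two new flasks.

| flask | starting material | temperature | remark | time |
|---|---|---|---|---|
| north-east | 0.35 M | 25 °C | run made earlier |  |
| east | 1.4 M | 36 °C | run made earlier |  |
| beta | 0.70 M | 40 °C |  | 80 min |
| eta | 0.70 M | 20 °C |  | 80 min |

- north-east (time / min: ring / %, starting material / %): 30.0: 13.6, 86.5; 60.0: 24.9, 71.7; 120: 34.4, 50.5; 180: 39.7, 35.8
- east (time / min: ring / %, starting material / %): 6.00: 10.7, 86.3; 20.0: 25.3, 67.2; 30.0: 34.6, 54.0; 50.0: 44.9, 36.0; 80.0: 54.1, 21.4; 90.0: 55.3, 16.3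

(readings scatter by 1 percentage point)

1. the flask with the highest amount of ring, in percent of the starting material charged ("all alike" if they lie within 1.5 percentage points) (beta / eta / all alike)
2. final ring, as a percentage of the starting material charged, in beta
3. final ring, as a percentage of the starting material charged, in eta

- the earlier runs were read with a standard deviation of 1 percentage point
- a reading or a percentage of ring counts all its forms, free or not

**Clock.** I read starting material as first-order decay. Its last reading gave 0.00571 /min in the north-east run and 0.0202 /min in the east run. Treating the difference as a temperature effect, although the charges differed too, gave 87.9 kJ/mol. So k came to 0.0312 /min in beta and 0.00312 /min in eta.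

**Even split.** The falling balance showed ring being lost. As my zero I took the symmetric case, which I called the even split: ring made, lost and returned with the same k, a curve that moves with time and not an equilibrium value. Ring is then (1 − exp(−2kt))/2, which gave 49.7% for beta and 19.6% for eta.

**Weak link.** Equal constants were the weak assumption. The north-east run's last ring reading, 39.7%, stood below its even split of 43.6%, so I formed the ring ratio, reading over even split, 0.911. The east run ended above its even split of 48.7%, yet at 30.0 min it still read 34.6% against 35.1%, with [ring] at 0.484 M. I kept the north-east ratio for beta because its reckoned [ring] of 0.317 M lay lower. That committed me to 45.2% in beta and 17.9% in eta.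

**Forecast.** The forecast gave 55% for beta and 18.5% for eta: “Beta clearly has more ring”.

**Result.** Beta gave 42.0% and eta 18.7%, so beta held more ring.

    ring ⇌ isomer of the product (K = 1.80, k = 4.30 × 10⁻⁴ /s, Ea = 86.0 kJ/mol, ΔH = −35.0 kJ/mol)
    2 starting material ⇌ open dimer (K = 3.50 /M, k = 2.20 × 10⁻⁵ /M/s, Ea = 65.0 kJ/mol, ΔH = 8.00 kJ/mol)
    starting material → ring (k = 4.70 × 10⁻⁴ /s, Ea = 86.0 kJ/mol)
    crystals ⇌ ring, rate k4*(cs4 - [ring]) while solid is left; crystals form when [ring] > cs4 (solubility = 0.280 M, k = 0.0860 /s)
    (constants at 40 °C)

**Warmer neighbour.** Against the even split, beta's ratio came out at 0.845 and eta's at 0.954, beside my 0.911. The neighbouring flask was eta run at 35 °C, with its charge and time held. There I reckoned k as 0.0180 /min and the even split as 47.2%, and the ratio turned that into 43.0%. The flask gave 41.5% ring, with 29.9% isomer of the product and 25% starting material.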